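**Retrosynthetic overview**
- Feature: the cyclobutane consists of the octyl-bearing CH, the allylic CH, the CH shared by three rings and the cyclopentane-side CH. It shares one edge with the cyclopentane and the adjacent edge with the CH=CH cyclohexene. The bonds octyl-C–cyclopentane-side CH and allylic CH–three-ring CH are cut together as ketene C=C plus cyclopentene C=C, which also opens the CH=CH cyclohexene.
- Octyl group: exo-CH2OTs plus heptyl Grignard. The exo-CHO is placed under thermodynamic control and comes from the cyclobutanone C=O by methoxymethylenation.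
- Vinylketene precursor: a (Z)-but-3-enoyl chloride arm on the tertiary carbinol carbon of a trans-fused tetrahydroindene enoate. The arm comes from axial acetylide addition to a 2-iodoenone, the ester from Pd carbonylation, and the cyclopentene from RCM of trans vinyl/allyl groups.
- Absolute configuration: Rh/(R)-BINAP desymmetrising vinylation of p-benzoquinone dimethyl monoketal. All other centres follow by substrate control; the secondary carbinol needs Luche reduction followed by Mitsunobu inversion.
- Ring order: enoate six-membered ring (from the quinone ketal), then cyclopentene (RCM), then CH=CH cyclohexene and cyclobutane together.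

Key step: step 18

Assumption: the sense of induction of (R)-BINAP–Rh in step 1 is taken from the model established for cyclohex-2-enone. If the other enantiomer of 3 should form, (S)-BINAP is used and nothing else changes.

Locants for the bicyclic compounds follow 3a,4,7,7a-tetrahydro-1H-indene. H-3a, 4-O and 7-O lie on one face; H-7a and the C4 carbon chain lie on the other.

**Step 1**
Reactants: 1 4,4-dimethoxycyclohexa-2,5-dien-1-one; 2 potassium vinyltrifluoroborate
Product: 3 (5R)-5-ethenyl-4,4-dimethoxycyclohex-2-en-1-one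
Conditions: [Rh(cod)2]BF4 (3 mol %), (R)-BINAP (3.3 mol %), Et3N, toluene/H2O, 23 °C; 1.2 equiv of 1
Reagents that add atoms: none
Why: Rhodium-catalysed asymmetric 1,4-addition of an alkenyltrifluoroborate (Hayashi–Miyaura type, known for quinone monoketals) desymmetrises the two homotopic enone arms of 1, the (R)-BINAP–Rh–vinyl species choosing the face and so setting C5 (R), while the excess of 1 holds back a second addition.

**Step 2**
Reactants: 3 (5R)-5-ethenyl-4,4-dimethoxycyclohex-2-en-1-one; 4 allyl bromide
Product: 6 (5S,6S)-5-ethenyl-4,4-dimethoxy-6-(prop-2-enyl)cyclohex-2-en-1-one (vinyl and allyl trans), via lithium dienolate 5 (not isolated)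
Conditions: LDA, THF, −78 °C; allyl bromide, DMPU, −78 → −30 °C
Reagents that add atoms: none
Why: Kinetic enolate alkylation: C6 carries the only acidic α-hydrogens (the other α-carbon is vinylic and C4 has no H), and allyl bromide approaches dienolate 5 anti to the neighbouring vinyl group, giving the trans-diequatorial and also thermodynamically preferred 5,6-relationship.

**Step 3**
Reactants: 6 (5S,6S)-5-ethenyl-4,4-dimethoxy-6-(prop-2-enyl)cyclohex-2-en-1-one
Product: 7 (1S,5S,6S)-5-ethenyl-4,4-dimethoxy-6-(prop-2-enyl)cyclohex-2-en-1-ol (OH trans to allyl, all-equatorial)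
Conditions: NaBH4, CeCl3·7H2O, MeOH, −78 °C
Reagents that add atoms: none
Why: Luche reduction gives 1,2-selectivity and, by axial hydride attack on the half-chair that holds both carbon substituents equatorial, the all-equatorial alcohol, which is the C1 epimer of what the target needs and is made deliberately for inversion.

**Step 4**
Reactants: 7 (1S,5S,6S)-allylic alcohol
Product: 8 (1R,5S,6S)-5-ethenyl-4,4-dimethoxy-6-(prop-2-enyl)cyclohex-2-en-1-yl 4-nitrobenzoate (O cis to allyl)
Conditions: 4-O2NC6H4CO2H, PPh3, DIAD, THF, 0 °C → rt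
Reagents that add atoms: 4-nitrobenzoic acid O=C(O)c1ccc(cc1)[N+](=O)[O-]
Why: Mitsunobu reaction: SN2 displacement of the oxyphosphonium ion by 4-nitrobenzoate inverts C1 to the pseudoaxial C–O bond that no simple hydride delivers, SN2' attack being blocked by the fully substituted ketal carbon next to C3 and ionisation by its inductive effect.

**Step 5**
Reactants: 8 (1R,5S,6S)-4-nitrobenzoate
Product: 9 (1R,5S,6S)-5-ethenyl-4,4-dimethoxy-6-(prop-2-enyl)cyclohex-2-en-1-ol (OH cis to allyl, trans to vinyl)
Conditions: K2CO3 (0.2 equiv), MeOH, 0 °C → rt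
Reagents that add atoms: none
Why: Carbonate-catalysed transesterification removes the activated aroyl group with retention at C1 and leaves ketal and alkenes untouched.

**Step 6**
Reactants: 9 (1R,5S,6S)-allylic alcohol
Product: 10 tert-butyldimethylsilyl ether of 9
Conditions: TBSCl, imidazole, DMAP (cat.), DMF, 40 °C
Reagents that add atoms: tert-butyldimethylsilyl chloride CC(C)(C)[Si](C)(C)Cl
Why: Standard imidazole-promoted silylation; the chloride is used because silyl triflates would ionise the allylic ketal, and TBS is chosen to last until step 24.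

**Step 7**
Reactants: 10 TBS ether ketal
Product: 11 (4R,5S,6S)-4-[(tert-butyldimethylsilyl)oxy]-6-ethenyl-5-(prop-2-enyl)cyclohex-2-en-1-one
Conditions: PPTS (cat.), acetone/H2O, rt
Reagents that add atoms: water O
Why: Acid-catalysed hydrolysis of an allylic dimethyl ketal runs through a stabilised oxocarbenium ion under conditions too mild to cleave the TBS ether or to enolise the new ketone towards its allylic C6–H.

**Step 8**
Reactants: 11 (4R,5S,6S)-enone
Product: 12 (4S,5S,6S)-4-[(tert-butyldimethylsilyl)oxy]-6-ethenyl-2-iodo-5-(prop-2-enyl)cyclohex-2-en-1-one (same spatial arrangement; the C4 descriptor changes through the iodine)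
Conditions: I2, pyridine/CH2Cl2, 0 °C → rt
Reagents that add atoms: iodine II
Why: Pyridine-mediated α-iodination of an enone (conjugate addition of pyridine, iodination of the enolate, elimination) places the handle for the ester at C2, the weak base leaving the C6 stereocentre and the isolated alkenes alone.

**Step 9**
Reactants: 13 but-3-yn-1-ol
Product: 14 4-(triethylsilyloxy)but-1-yne
Conditions: TESCl, imidazole, CH2Cl2, 0 °C → rt
Reagents that add atoms: chlorotriethylsilane CC[Si](Cl)(CC)CC
Why: Routine silylation masks the hydroxyl proton so that one equivalent of base makes a soluble acetylide.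

**Step 10**
Reactants: 12 (4S,5S,6S)-2-iodoenone; 14 4-(triethylsilyloxy)but-1-yne
Product: 16 (1S,4S,5S,6S)-4-[(tert-butyldimethylsilyl)oxy]-6-ethenyl-2-iodo-5-(prop-2-enyl)-1-[4-(triethylsilyloxy)but-1-ynyl]cyclohex-2-en-1-ol (alkynyl cis to vinyl; OH cis to OTBS), via lithium acetylide 15 (not isolated)
Conditions: 14 (1.5 equiv), n-BuLi (1.4 equiv), THF, −78 °C; then 12, −78 °C; aq. NH4Cl
Reagents that add atoms: none
Why: 1,2-Addition of a lithium acetylide to a ketone: the slim nucleophile attacks the half-chair axially, on the face opposite the pseudoaxial OTBS group, which sets the tertiary carbinol with alkynyl cis to vinyl and OH cis to OTBS, while low temperature, the modest basicity of the acetylide and the absence of free n-BuLi guard against enolisation at C6 and I/Li exchange.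

**Step 11**
Reactants: 16 tertiary propargylic alcohol
Product: 17 bis-TES ether (tertiary O-TES derivative of 16)
Conditions: TESOTf, 2,6-lutidine, CH2Cl2, −78 → 0 °C
Reagents that add atoms: triethylsilyl triflate CC[Si](CC)(CC)OS(=O)(=O)C(F)(F)F
Why: Silyl triflate/lutidine silylation of a hindered tertiary alcohol; TES is chosen over TMS because this ether later sits next to a cis-disposed acyl chloride and must resist methanolysis, mild acid and acylative cleavage to a δ-lactone.

**Step 12**
Reactants: 17 bis-TES ether
Product: 18 (3aS,4S,7S,7aS)-7-[(tert-butyldimethylsilyl)oxy]-5-iodo-4-[(triethylsilyl)oxy]-4-[4-(triethylsilyloxy)but-1-ynyl]-3a,4,7,7a-tetrahydro-1H-indene (trans ring fusion)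
Conditions: Grubbs II (5 mol %), CH2Cl2 (5 mM), reflux
Reagents that add atoms: none
Why: Ring-closing metathesis of the 1,6-diene formed by the trans-diequatorial vinyl and allyl groups gives the cyclopentene and carries their trans relationship into the ring fusion; the alkynyl group is 1,3-trans to the allyl group and cannot take part in enyne ring closure, and the trisubstituted vinyl iodide is inert.

**Step 13**
Reactants: 18 hydrindene vinyl iodide
Product: 19 methyl (3aS,4S,7S,7aS)-7-[(tert-butyldimethylsilyl)oxy]-4-[(triethylsilyl)oxy]-4-[4-(triethylsilyloxy)but-1-ynyl]-3a,4,7,7a-tetrahydro-1H-indene-5-carboxylate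
Conditions: Pd(OAc)2 (10 mol %), dppf, CO (1 atm), Et3N, MeOH/DMF, 60 °C
Reagents that add atoms: carbon monoxide [C-]#[O+]; methanol CO
Why: Palladium-catalysed alkoxycarbonylation of a vinyl iodide (oxidative addition, CO insertion, methanolysis) installs the ester only after all carbanion chemistry on this ring is finished, so that no doubly activated alkene ever meets a nucleophile.

**Step 14**
Reactants: 19 bis-TES enoate
Product: 20 methyl (3aS,4S,7S,7aS)-7-[(tert-butyldimethylsilyl)oxy]-4-(4-hydroxybut-1-ynyl)-4-[(triethylsilyl)oxy]-3a,4,7,7a-tetrahydro-1H-indene-5-carboxylate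
Conditions: PPTS (0.1 equiv), MeOH/CH2Cl2, 0 °C
Reagents that add atoms: none
Why: Acid-catalysed methanolysis distinguishes silyl ethers by steric access, so the primary TES ether goes while the tertiary TES and secondary TBS ethers stay.

**Step 15**
Reactants: 20 homopropargylic alcohol
Product: 21 methyl (3aS,4R,7S,7aS)-7-[(tert-butyldimethylsilyl)oxy]-4-[(1Z)-4-hydroxybut-1-enyl]-4-[(triethylsilyl)oxy]-3a,4,7,7a-tetrahydro-1H-indene-5-carboxylate
Conditions: H2 (1 atm), Lindlar catalyst, quinoline, EtOAc, rt
Reagents that add atoms: none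
Why: Lindlar semihydrogenation adds H2 syn to the alkyne and gives the (Z)-alkene that the later ring needs, the poisoned catalyst leaving the disubstituted cyclopentene and the enoate untouched.

**Step 16**
Reactants: 21 (Z)-homoallylic alcohol
Product: 22 (3Z)-4-[(3aS,4R,7S,7aS)-7-(TBSO)-5-(methoxycarbonyl)-4-(TESO)-3a,4,7,7a-tetrahydro-1H-inden-4-yl]but-3-enoic acid
Conditions: TEMPO (20 mol %), PhI(OAc)2 (2.5 equiv), MeCN/pH 7 buffer, rt
Reagents that add atoms: water O
Why: Oxoammonium (TEMPO/PhI(OAc)2) oxidation takes the primary alcohol through the aldehyde hydrate to the acid near neutral pH, which keeps the β,γ-(Z)-alkene out of conjugation and the silyl ethers in place.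

**Step 17**
Reactants: 22 (Z)-β,γ-unsaturated acid
Product: 23 methyl (3aS,4R,7S,7aS)-7-[(tert-butyldimethylsilyl)oxy]-4-[(1Z)-4-chloro-4-oxobut-1-enyl]-4-[(triethylsilyl)oxy]-3a,4,7,7a-tetrahydro-1H-indene-5-carboxylate
Conditions: 1-chloro-N,N,2-trimethylprop-1-en-1-amine, CH2Cl2, 0 °C; evaporated and used crude
Reagents that add atoms: 1-chloro-N,N,2-trimethylprop-1-en-1-amine CC(C)=C(Cl)N(C)C
Why: The α-chloroenamine converts the acid into its chloride under neutral conditions without HCl, so that the TES ether and the non-conjugated (Z)-alkene survive, and the chloride is used at once.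

**Step 18**
Reactants: 23 (Z)-β,γ-unsaturated acid chloride
Product: 25 tetracyclic cyclobutanone (methyl ester with OTES and OTBS retained; cyclobutanone cis-fused to the cyclopentane and to the new CH=CH cyclohexene on the face that carried the arm), via vinylketene 24 (not isolated)
Conditions: Et3N (5 equiv), toluene (final 2 mM), reflux; 23 added by syringe pump over 8 h
Reagents that add atoms: none
Why: Et3N removes one of the CH2 protons of the arm (α to COCl and allylic) and chloride leaves, giving the (Z)-vinylketene 24, whose electrophilic central carbon is attacked by the cyclopentene π bond in a concerted, asynchronous [π2s+π2a] cycloaddition; the closest known reaction type is the intramolecular [2+2] cycloaddition of ketenes and vinylketenes generated from acid chlorides with tethered unactivated alkenes, for which closures to bicyclo[4.2.0]octanones are known but slower than those to bicyclo[3.2.0]heptanones. The cyclobutanone closes through the two new bonds carbonyl carbon–C2 and α-carbon–C3 of the indene, and the second bond closes at the same time the cyclohexene (α-carbon, CH=CH, C4, C3a, C3) in the fused mode of a four-atom tether, the bridged mode (a seven-membered ring spanned by the carbonyl carbon) being excluded by strain since the alkene is electronically unbiased. The pseudoaxial arm on C4 can reach only the cyclopentene face that carries C4 at C3a, which fixes C3 and, through suprafacial addition, C2 (cis hydrogens), and the α-carbon is fixed because a six-membered ring holding a (Z)-alkene can only be cis-fused to the four-membered ring. The step needs chemoselectivity for C2=C3 over the nearer C5=C6 bond (three-atom tether), and the ester secures it by making C5=C6 electron-poor and trisubstituted, so that the electrophilic ketene passes it by. C4 is quaternary, so the (Z)-vinylketene has no δ-hydrogen for a 1,5-H shift, the TES ether resists acylative cleavage to the δ-lactone, and slow addition at high dilution holds back dimerisation.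

**Step 19**
Reactants: 25 tetracyclic cyclobutanone
Product: 26 (methoxymethylidene)cyclobutane (E/Z mixture at the enol ether)
Conditions: Ph3P(CH2OMe)Cl, KHMDS, THF, 0 °C; then 25, 0 °C → rt
Reagents that add atoms: (methoxymethyl)triphenylphosphonium chloride COC[P+](c1ccccc1)(c1ccccc1)c1ccccc1.[Cl-]
Why: Wittig methoxymethylenation: the strained, electrophilic cyclobutanone is open on its convex face, enolisation is reversible and cannot change the ring-locked α-centres, and the hindered conjugated ester does not react with the ylide.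

**Step 20**
Reactants: 26 enol ether
Product: 28 exo-aldehyde (formyl group on the convex face of the cyclobutane and trans to both neighbouring ring bonds), via endo-aldehyde 27 (not isolated)
Conditions: PPTS (0.3 equiv), acetone/H2O, 45 °C; crude product, DBU (0.3 equiv), CH2Cl2, rt
Reagents that add atoms: water O
Why: Enol ether hydrolysis protonates the ring carbon from the convex face and gives mainly endo-aldehyde 27, and base-mediated epimerisation through the enolate then moves the formyl group to the convex face, which sets the last stereocentre under thermodynamic control (loss of the tertiary TES group here would not harm the later steps).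

**Step 21**
Reactants: 28 exo-aldehyde
Product: 29 exo-hydroxymethyl compound
Conditions: NaBH4, MeOH, 0 °C
Reagents that add atoms: none
Why: Borohydride reduction is chemoselective for the aldehyde over the conjugated ester and freezes the configuration at the former α-carbon.

**Step 22**
Reactants: 29 exo-hydroxymethyl compound
Product: 30 exo-(tosyloxymethyl) compound
Conditions: TsCl, Et3N, DMAP (cat.), CH2Cl2, 0 °C → rt
Reagents that add atoms: 4-toluenesulfonyl chloride Cc1ccc(cc1)S(=O)(=O)Cl
Why: Sulfonylation of the only free, primary hydroxyl group; a tosylate is preferred to an iodide because it couples by an SN2-type path without a cyclobutylmethyl radical that could open the ring.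

**Step 23**
Reactants: 30 tosylate; 31 heptylmagnesium bromide
Product: 32 octyl tetracycle (methyl ester, OTES, OTBS)
Conditions: 31 (2 equiv), Li2CuCl4 (5 mol %), THF, −40 → 0 °C
Reagents that add atoms: none
Why: Copper-catalysed alkyl–alkyl cross-coupling of a Grignard reagent with a primary tosylate (Kochi-type Li2CuCl4 catalysis) is fast at low temperature, where the α-branched cyclic enoate flanked by OTES and OTBS groups is slow in both 1,2- and 1,4-addition.

**Step 24**
Reactants: 32 bis-silyl ether
Product: 33 diol methyl ester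
Conditions: TBAF (4 equiv), THF, 0 °C → rt
Reagents that add atoms: none
Why: Fluoride-induced desilylation removes both silyl groups in a non-acidic medium that spares the doubly allylic tertiary alcohol, and neither alkoxide can lactonise onto the ester for geometric reasons.

**Step 25**
Reactants: 33 diol methyl ester
Product: 34 target CNP0106718.3
Conditions: LiOH, THF/MeOH/H2O, 40 °C; 1 M HCl to pH 4, 0 °C
Reagents that add atoms: lithium hydroxide [Li+].[OH-]
Why: Saponification (BAc2) of the methyl ester touches no stereocentre, and acidification only to pH 4 in the cold avoids ionisation of the tertiary allylic alcohol.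

**Compound list**
1 | 4,4-dimethoxycyclohexa-2,5-dien-1-one | COC1(OC)C=CC(=O)C=C1 | starting material
2 | potassium vinyltrifluoroborate | C=C[B-](F)(F)F.[K+] | starting material
3 | (5R)-5-ethenyl-4,4-dimethoxycyclohex-2-en-1-one | COC1(OC)C=CC(=O)C[C@@H]1C=C | intermediate
4 | allyl bromide | C=CCBr | starting material
5 | lithium dienolate of 3 | COC1(OC)C=CC(O[Li])=C[C@@H]1C=C | intermediate
6 | (5S,6S)-5-ethenyl-4,4-dimethoxy-6-(prop-2-enyl)cyclohex-2-en-1-one | COC1(OC)C=CC(=O)[C@@H](CC=C)[C@@H]1C=C | intermediate
7 | (1S,5S,6S)-5-ethenyl-4,4-dimethoxy-6-(prop-2-enyl)cyclohex-2-en-1-ol | COC1(OC)C=C[C@H](O)[C@@H](CC=C)[C@@H]1C=C | intermediate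
8 | (1R,5S,6S)-5-ethenyl-4,4-dimethoxy-6-(prop-2-enyl)cyclohex-2-en-1-yl 4-nitrobenzoate | COC1(OC)C=C[C@@H](OC(=O)c2ccc(cc2)[N+](=O)[O-])[C@@H](CC=C)[C@@H]1C=C | intermediate
9 | (1R,5S,6S)-5-ethenyl-4,4-dimethoxy-6-(prop-2-enyl)cyclohex-2-en-1-ol | COC1(OC)C=C[C@@H](O)[C@@H](CC=C)[C@@H]1C=C | intermediate
10 | TBS ether of 9 | COC1(OC)C=C[C@@H](O[Si](C)(C)C(C)(C)C)[C@@H](CC=C)[C@@H]1C=C | intermediate
11 | (4R,5S,6S)-4-(TBSO)-6-ethenyl-5-(prop-2-enyl)cyclohex-2-en-1-one | O=C1C=C[C@@H](O[Si](C)(C)C(C)(C)C)[C@@H](CC=C)[C@@H]1C=C | intermediate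
12 | (4S,5S,6S)-4-(TBSO)-6-ethenyl-2-iodo-5-(prop-2-enyl)cyclohex-2-en-1-one | O=C1C(I)=C[C@@H](O[Si](C)(C)C(C)(C)C)[C@@H](CC=C)[C@@H]1C=C | intermediate
13 | but-3-yn-1-ol | C#CCCO | starting material
14 | 4-(triethylsilyloxy)but-1-yne | C#CCCO[Si](CC)(CC)CC | intermediate
15 | lithium acetylide of 14 | [Li]C#CCCO[Si](CC)(CC)CC | intermediate
16 | (1S,4S,5S,6S) tertiary propargylic alcohol | CC[Si](CC)(CC)OCCC#C[C@]1(O)C(I)=C[C@@H](O[Si](C)(C)C(C)(C)C)[C@@H](CC=C)[C@@H]1C=C | intermediate
17 | bis-TES ether of 16 | CC[Si](CC)(CC)OCCC#C[C@]1(O[Si](CC)(CC)CC)C(I)=C[C@@H](O[Si](C)(C)C(C)(C)C)[C@@H](CC=C)[C@@H]1C=C | intermediate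
18 | trans-fused 5-iodotetrahydroindene | CC[Si](CC)(CC)OCCC#C[C@]1(O[Si](CC)(CC)CC)C(I)=C[C@@H](O[Si](C)(C)C(C)(C)C)[C@H]2CC=C[C@@H]21 | intermediate
19 | tetrahydroindene-5-carboxylate, bis-TES | CC[Si](CC)(CC)OCCC#C[C@]1(O[Si](CC)(CC)CC)C(C(=O)OC)=C[C@@H](O[Si](C)(C)C(C)(C)C)[C@H]2CC=C[C@@H]21 | intermediate
20 | homopropargylic alcohol | OCCC#C[C@]1(O[Si](CC)(CC)CC)C(C(=O)OC)=C[C@@H](O[Si](C)(C)C(C)(C)C)[C@H]2CC=C[C@@H]21 | intermediate
21 | (Z)-homoallylic alcohol | OCC/C=C\[C@]1(O[Si](CC)(CC)CC)C(C(=O)OC)=C[C@@H](O[Si](C)(C)C(C)(C)C)[C@H]2CC=C[C@@H]21 | intermediate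
22 | (Z)-β,γ-unsaturated acid | OC(=O)C/C=C\[C@]1(O[Si](CC)(CC)CC)C(C(=O)OC)=C[C@@H](O[Si](C)(C)C(C)(C)C)[C@H]2CC=C[C@@H]21 | intermediate
23 | (Z)-β,γ-unsaturated acid chloride (key-step precursor) | O=C(Cl)C/C=C\[C@]1(O[Si](CC)(CC)CC)C(C(=O)OC)=C[C@@H](O[Si](C)(C)C(C)(C)C)[C@H]2CC=C[C@@H]21 | intermediate
24 | (Z)-vinylketene | O=C=C/C=C\[C@]1(O[Si](CC)(CC)CC)C(C(=O)OC)=C[C@@H](O[Si](C)(C)C(C)(C)C)[C@H]2CC=C[C@@H]21 | intermediate
25 | tetracyclic cyclobutanone (key-step product) | O=C1[C@@H]2C=C[C@]3(O[Si](CC)(CC)CC)C(C(=O)OC)=C[C@@H](O[Si](C)(C)C(C)(C)C)[C@H]4C[C@H]1[C@H]2[C@@H]43 | intermediate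
26 | (methoxymethylidene)cyclobutane, E/Z | COC=C1[C@@H]2C=C[C@]3(O[Si](CC)(CC)CC)C(C(=O)OC)=C[C@@H](O[Si](C)(C)C(C)(C)C)[C@H]4C[C@H]1[C@H]2[C@@H]43 | intermediate
27 | endo-aldehyde | O=C[C@@H]1[C@@H]2C=C[C@]3(O[Si](CC)(CC)CC)C(C(=O)OC)=C[C@@H](O[Si](C)(C)C(C)(C)C)[C@H]4C[C@H]1[C@H]2[C@@H]43 | intermediate
28 | exo-aldehyde | O=C[C@H]1[C@@H]2C=C[C@]3(O[Si](CC)(CC)CC)C(C(=O)OC)=C[C@@H](O[Si](C)(C)C(C)(C)C)[C@H]4C[C@H]1[C@H]2[C@@H]43 | intermediate
29 | exo-hydroxymethyl compound | OC[C@H]1[C@@H]2C=C[C@]3(O[Si](CC)(CC)CC)C(C(=O)OC)=C[C@@H](O[Si](C)(C)C(C)(C)C)[C@H]4C[C@H]1[C@H]2[C@@H]43 | intermediate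
30 | exo-(tosyloxymethyl) compound | Cc1ccc(cc1)S(=O)(=O)OC[C@H]1[C@@H]2C=C[C@]3(O[Si](CC)(CC)CC)C(C(=O)OC)=C[C@@H](O[Si](C)(C)C(C)(C)C)[C@H]4C[C@H]1[C@H]2[C@@H]43 | intermediate
31 | heptylmagnesium bromide (commercial solution) | CCCCCCC[Mg]Br | starting material
32 | octyl tetracycle, methyl ester, OTES, OTBS | CCCCCCCC[C@H]1[C@@H]2C=C[C@]3(O[Si](CC)(CC)CC)C(C(=O)OC)=C[C@@H](O[Si](C)(C)C(C)(C)C)[C@H]4C[C@H]1[C@H]2[C@@H]43 | intermediate
33 | diol methyl ester | CCCCCCCC[C@H]1[C@@H]2C=C[C@]3(O)C(C(=O)OC)=C[C@@H](O)[C@H]4C[C@H]1[C@H]2[C@@H]43 | intermediate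
34 | CNP0106718.3 | CCCCCCCC[C@H]1[C@@H]2C=C[C@]3(O)C(C(=O)O)=C[C@@H](O)[C@H]4C[C@H]1[C@H]2[C@@H]43 | target

**Step count**
Total steps: 25. Longest linear sequence: 24 (steps 1–8 and 10–25, from 1 to 34).

**Steps most likely to fail**

Step 18. Closure over the four-atom tether may be slow. Ketene dimerisation, electrocyclic closure of the (Z)-vinylketene to a cyclobutenone, or acylative loss of the neighbouring silyl ether could then overtake the cycloaddition. The fallback replaces the ketene by the more electrophilic keteniminium ion. It sets out from acid 22, which is coupled with pyrrolidine (EDC·HCl, HOBt, CH2Cl2) to the pyrrolidine amide F1. Tf2O and 2,4,6-collidine in refluxing 1,2-dichloroethane give the keteniminium triflate F2, which should add to the cyclopentene with the same regio- and facial sense to the cyclobutaniminium triflate F3. Hydrolysis with aqueous NaHCO3 returns to the route at cyclobutanone 25.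

Step 23. The Grignard or cuprate species may attack the methyl enoate (1,2- or 1,4-addition), or substitution at the β-branched cyclobutylmethyl carbon may be sluggish. The fallback changes to an ester-tolerant palladium-catalysed alkyl–alkyl Suzuki–Miyaura coupling. It sets out from alcohol 29, which is converted (CBr4, PPh3, CH2Cl2) into the exo-bromomethyl compound F4. Hept-1-ene and 9-BBN give B-heptyl-9-BBN F5. Pd(OAc)2, PCy3 and K3PO4·H2O in THF at rt join the two and return to the route at 32.

Step 19. The basic ylide may only enolise the doubly activated α-CH, or nucleophilic addition may trigger cleavage of the strained ring instead of olefination. The fallback brings in the extra carbon without base and corrects its configuration afterwards. It sets out from 25, which is methylenated with Cp2TiMe2 (1.2 equiv, toluene, 65 °C) to the exocyclic methylene compound F6. 9-BBN hydroborates this 1,1-disubstituted alkene from the convex face to the B-alkyl-9-BBN adduct F7, and NaBO3 oxidation gives the endo-hydroxymethyl compound F8. Dess–Martin oxidation returns to the route at endo-aldehyde 27, which the DBU treatment of step 20 converts into 28.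

**Further compounds**
F1 | step 18 | pyrrolidine amide of 22 | O=C(N5CCCC5)C/C=C\[C@]1(O[Si](CC)(CC)CC)C(C(=O)OC)=C[C@@H](O[Si](C)(C)C(C)(C)C)[C@H]2CC=C[C@@H]21
F2 | step 18 | keteniminium triflate | [O-]S(=O)(=O)C(F)(F)F.C5CC[N+](C5)=C=C/C=C\[C@]1(O[Si](CC)(CC)CC)C(C(=O)OC)=C[C@@H](O[Si](C)(C)C(C)(C)C)[C@H]2CC=C[C@@H]21
F3 | step 18 | cyclobutaniminium triflate | [O-]S(=O)(=O)C(F)(F)F.C5CC[N+](C5)=C1[C@@H]2C=C[C@]3(O[Si](CC)(CC)CC)C(C(=O)OC)=C[C@@H](O[Si](C)(C)C(C)(C)C)[C@H]4C[C@H]1[C@H]2[C@@H]43
F4 | step 23 | exo-bromomethyl compound | BrC[C@H]1[C@@H]2C=C[C@]3(O[Si](CC)(CC)CC)C(C(=O)OC)=C[C@@H](O[Si](C)(C)C(C)(C)C)[C@H]4C[C@H]1[C@H]2[C@@H]43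
F5 | step 23 | B-heptyl-9-BBN | CCCCCCCB1C2CCCC1CCC2
F6 | step 19 | exocyclic methylene compound | C=C1[C@@H]2C=C[C@]3(O[Si](CC)(CC)CC)C(C(=O)OC)=C[C@@H](O[Si](C)(C)C(C)(C)C)[C@H]4C[C@H]1[C@H]2[C@@H]43
F7 | step 19 | B-alkyl-9-BBN adduct (endo) | C(B5C6CCCC5CCC6)[C@@H]1[C@@H]2C=C[C@]3(O[Si](CC)(CC)CC)C(C(=O)OC)=C[C@@H](O[Si](C)(C)C(C)(C)C)[C@H]4C[C@H]1[C@H]2[C@@H]43
F8 | step 19 | endo-hydroxymethyl compound | OC[C@@H]1[C@@H]2C=C[C@]3(O[Si](CC)(CC)CC)C(C(=O)OC)=C[C@@H](O[Si](C)(C)C(C)(C)C)[C@H]4C[C@H]1[C@H]2[C@@H]43
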